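**Plan**

1. Locants follow longipinane: C1 is the ketone carbon, C3 carries the secondary methyl, C4–C5–C11–C10 is the cyclobutane, C6 is the gem-dimethyl carbon, C7–C9 are the three carbinols, C10 is the quaternary methyl carbon.
2. Retrosynthesis cuts the three angelate C–O bonds, the C8/C9 hydroxyls (back to a C8=C9 alkene), the C3 methyl (back to a C2=C3 enone), and then in one stroke the cyclobutane bond C5–C11 and the seven-ring bond C9–C10. The open-chain precursor is cut at C5–C6 (aldol) into a cyclohexene aldehyde and a silyl ynone.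
3. Forward, the six-membered ring comes from Hagemann's ester, the C5–C9 chain is joined by a Mukaiyama aldol, and one cationic cascade, a formal (5+2) annulation of C5–C9 across C10=C11, closes the cyclobutane and then the cycloheptene.
4. The enabling feature is the 3-methyl-homoallyl array C5(OMs)–C4–C10(CH3)=C11 inside the cyclohexene ring. Ionisation at C5 becomes a tertiary cyclobutyl cation at C10, and a (Z)-vinylsilane at C8=C9, five carbons along the chain, ends the cascade. The C1 silyl ether (ketone held at the alcohol level), the mesylate and the C-silyl group are helpers, removed in or after the cascade.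
5. Stereochemistry: C4 by separating the two diastereomers that CBS reduction makes from racemic Hagemann's ester; C5 by Felkin–Anh addition; C7 by Noyori transfer hydrogenation; C10 and C11 from the geometry of the cascade; C3 by cuprate addition anti to the C10 bridge; C8 and C9 by osmylation anti to the C7 oxygen.

Key step: step 11

**Route**

Step 1
Reactants: 1 isobutyryl chloride; 2 bis(trimethylsilyl)acetylene
Product: 3 4-methyl-1-(trimethylsilyl)pent-1-yn-3-one
Conditions: AlCl3, CH2Cl2, 0 °C
Reagents that add atoms: none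
Why: Friedel–Crafts-type acylation of the alkynylsilane with ipso loss of one silyl group should give the silyl-capped ynone, and no stereocentre is formed.

Step 2
Reactants: 3 4-methyl-1-(trimethylsilyl)pent-1-yn-3-one
Product: 4 4-methyl-1-(trimethylsilyl)-3-(trimethylsilyloxy)pent-3-en-1-yne
Conditions: Me3SiOTf, Et3N, CH2Cl2, 0 °C
Reagents that add atoms: trimethylsilyl trifluoromethanesulfonate C[Si](C)(C)OS(=O)(=O)C(F)(F)F
Why: soft enolisation and O-silylation (silyl enol ether formation) can occur only at the isopropyl methine, the single enolisable position, so one tetrasubstituted enol silane with no stereochemical issue should result.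

Step 3
Reactants: 5 racemic ethyl 2-methyl-4-oxocyclohex-2-ene-1-carboxylate (Hagemann's ester)
Product: 6 ethyl (1R,4S)-4-hydroxy-2-methylcyclohex-2-ene-1-carboxylate (cis)
Conditions: (R)-2-methyl-CBS-oxazaborolidine (cat.), BH3·SMe2, THF, −20 °C; then chromatographic separation of the cis and trans alcohols
Reagents that add atoms: none
Why: the Corey–Bakshi–Shibata reduction delivers hydride to one face of the enone carbonyl under catalyst control and should set the carbinol centre as (4S) in both enantiomers of 5, which turns the racemate into two separable diastereomers, of which the cis alcohol 6 carries the (1R) ester-bearing carbon that becomes C4.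

Step 4
Reactants: 6 ethyl (1R,4S)-4-hydroxy-2-methylcyclohex-2-ene-1-carboxylate
Product: 7 ethyl (1R,4S)-4-(tert-butyldimethylsilyloxy)-2-methylcyclohex-2-ene-1-carboxylate
Conditions: tBuMe2SiCl, imidazole, DMF, rt
Reagents that add atoms: tert-butyldimethylsilyl chloride CC(C)(C)[Si](C)(C)Cl
Why: imidazole-promoted silyl ether formation masks the allylic alcohol, which is the future ketone held at the alcohol level until step 13, without touching a stereocentre.

Step 5
Reactants: 7 ethyl (1R,4S)-4-(tert-butyldimethylsilyloxy)-2-methylcyclohex-2-ene-1-carboxylate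
Product: 8 (1R,4S)-4-(tert-butyldimethylsilyloxy)-2-methylcyclohex-2-ene-1-carbaldehyde
Conditions: iBu2AlH, CH2Cl2, −78 °C; potassium sodium tartrate work-up; used crude
Reagents that add atoms: none
Why: partial ester reduction with iBu2AlH should stop at the aldehyde because the aluminium hemiacetal is stable at −78 °C, and the α-stereocentre is kept by low temperature, a neutral work-up and immediate use of 8.

Step 6
Reactants: 8 (1R,4S)-4-(tert-butyldimethylsilyloxy)-2-methylcyclohex-2-ene-1-carbaldehyde; 4 4-methyl-1-(trimethylsilyl)-3-(trimethylsilyloxy)pent-3-en-1-yne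
Product: 9 (5S)-5-[(1R,4S)-4-(tert-butyldimethylsilyloxy)-2-methylcyclohex-2-en-1-yl]-5-hydroxy-4,4-dimethyl-1-(trimethylsilyl)pent-1-yn-3-one
Conditions: BF3·OEt2, CH2Cl2, −78 °C; aq. NaHCO3
Reagents that add atoms: none
Why: Mukaiyama aldol addition of the enol silane to the BF3-activated aldehyde should follow the Felkin–Anh model, the nucleophile entering anti to the sp2 ring carbon of the α-stereocentre, which sets the new carbinol carbon (the future C5) as (5S) and builds the quaternary gem-dimethyl carbon in the same bond.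

Step 7
Reactants: 9 (5S)-5-[(1R,4S)-4-(tert-butyldimethylsilyloxy)-2-methylcyclohex-2-en-1-yl]-5-hydroxy-4,4-dimethyl-1-(trimethylsilyl)pent-1-yn-3-one
Product: 10 (1S)-1-[(1R,4S)-4-(tert-butyldimethylsilyloxy)-2-methylcyclohex-2-en-1-yl]-2,2-dimethyl-3-oxo-5-(trimethylsilyl)pent-4-yn-1-yl methanesulfonate
Conditions: MeSO2Cl, Et3N, CH2Cl2, 0 °C
Reagents that add atoms: methanesulfonyl chloride CS(=O)(=O)Cl
Why: mesylation through the sulfene works even for hindered neopentylic alcohols and keeps the carbinol configuration, and the β-mesyloxy ketone cannot eliminate because the carbon between carbonyl and sulfonate is quaternary.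

Step 8
Reactants: 10 (1S)-1-[(1R,4S)-4-(tert-butyldimethylsilyloxy)-2-methylcyclohex-2-en-1-yl]-2,2-dimethyl-3-oxo-5-(trimethylsilyl)pent-4-yn-1-yl methanesulfonate
Product: 11 (1S,3S)-1-[(1R,4S)-4-(tert-butyldimethylsilyloxy)-2-methylcyclohex-2-en-1-yl]-3-hydroxy-2,2-dimethyl-5-(trimethylsilyl)pent-4-yn-1-yl methanesulfonate
Conditions: RuCl[(S,S)-TsDPEN](p-cymene) (cat.), iPrOH, rt
Reagents that add atoms: none
Why: Noyori asymmetric transfer hydrogenation reduces the ynone carbonyl under control of the (S,S)-TsDPEN ligand, the alkyne acting as the larger flanking group, which should set the propargylic carbinol (the future C7) as (3S) independently of the other stereocentres.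

Step 9
Reactants: 11 (1S,3S)-1-[(1R,4S)-4-(tert-butyldimethylsilyloxy)-2-methylcyclohex-2-en-1-yl]-3-hydroxy-2,2-dimethyl-5-(trimethylsilyl)pent-4-yn-1-yl methanesulfonate
Product: 12 (1S,3S)-1-[(1R,4S)-4-(tert-butyldimethylsilyloxy)-2-methylcyclohex-2-en-1-yl]-2,2-dimethyl-3-(triisopropylsilyloxy)-5-(trimethylsilyl)pent-4-yn-1-yl methanesulfonate
Conditions: iPr3SiOTf, 2,6-lutidine, CH2Cl2, 0 °C
Reagents that add atoms: triisopropylsilyl trifluoromethanesulfonate CC(C)[Si](OS(=O)(=O)C(F)(F)F)(C(C)C)C(C)C
Why: silylation with the silyl triflate and a hindered pyridine base protects the hindered propargylic alcohol as a bulky, weakly nucleophilic ether that cannot take part in the cation chemistry of step 11, with no change at any stereocentre.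

Step 10
Reactants: 12 (1S,3S)-1-[(1R,4S)-4-(tert-butyldimethylsilyloxy)-2-methylcyclohex-2-en-1-yl]-2,2-dimethyl-3-(triisopropylsilyloxy)-5-(trimethylsilyl)pent-4-yn-1-yl methanesulfonate
Product: 13 (1S,3R,4Z)-1-[(1R,4S)-4-(tert-butyldimethylsilyloxy)-2-methylcyclohex-2-en-1-yl]-2,2-dimethyl-3-(triisopropylsilyloxy)-5-(trimethylsilyl)pent-4-en-1-yl methanesulfonate
Conditions: H2 (1 atm), Pd/CaCO3 poisoned with Pb(OAc)2, quinoline, EtOAc, rt
Reagents that add atoms: none
Why: Lindlar semihydrogenation adds H2 syn to the silylalkyne and should stop at the (Z)-vinylsilane, the geometry needed for an endocyclic alkene in step 11, while the trisubstituted ring alkene is left untouched.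

Step 11
Reactants: 13 (1S,3R,4Z)-1-[(1R,4S)-4-(tert-butyldimethylsilyloxy)-2-methylcyclohex-2-en-1-yl]-2,2-dimethyl-3-(triisopropylsilyloxy)-5-(trimethylsilyl)pent-4-en-1-yl methanesulfonate
Product: 15 (1S,4S,5S,7R,10R,11R)-1-(tert-butyldimethylsilyloxy)-7-(triisopropylsilyloxy)-3-demethyllongipin-8-ene, via tertiary cyclobutyl cation 14 (not isolated)
Conditions: (CF3)2CHOH, 2,6-lutidine, 50 °C
Reagents that add atoms: none
Why: Proposed new method: ionisation of the secondary mesylate at C5 is assisted from the rear by the homoallylic C10=C11 double bond, which lies under the pseudoaxial side chain (allylic strain from the C10 methyl), so C11 bonds to C5 with inversion and the charge moves to the methyl-bearing C10 to give tertiary cyclobutyl cation 14; the (Z)-vinylsilane then attacks C10 through its silicon-bearing carbon C9 and loses the silyl group, which closes the cycloheptene with the C8=C9 bond in place. The closest known reaction types are the solvolytic homoallyl-to-cyclobutyl rearrangement of 3-methylbut-3-enyl sulfonates and the vinylsilane-terminated cation–olefin cyclisation; their combination in one cascade, and the use of the first to build a bicyclo[3.1.1]heptane, are new. The four-membered ring closes by π-participation (C11 onto C5, formally 4-endo) and the seven-membered ring by 7-endo ipso attack of the vinylsilane on the cation. C5 is set by inversion at the sulfonate carbon (configured in step 6), C11 and C10 by the face of the ring alkene that carries the side chain (C4, fixed in step 3) and by the five-atom tether, which can reach only the lobe of the cation on the side of the C5 bridge, while C7 and C1 are carried through. The step needs π-participation to outrun hydride shift from C4, methyl shift from C6 and direct attack of the vinylsilane on C5; the anti-periplanar alignment of the leaving group with the ring π bond, the tertiary nature of cation 14 and the disfavoured 5-endo mode of direct attack should secure this, and the buffered, non-nucleophilic solvent limits capture of 14 by solvent and protodesilylation.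

Step 12
Reactants: 15 (1S,4S,5S,7R,10R,11R)-1-(tert-butyldimethylsilyloxy)-7-(triisopropylsilyloxy)-3-demethyllongipin-8-ene
Product: 16 (1S,4S,5S,7R,10R,11R)-7-(triisopropylsilyloxy)-3-demethyllongipin-8-en-1-ol
Conditions: HF·pyridine, pyridine, THF, 0 °C
Reagents that add atoms: none
Why: selective desilylation with buffered HF·pyridine should cleave the less hindered secondary tert-butyldimethylsilyl ether at C1 faster than the triisopropylsilyl ether at C7, which is flanked by the quaternary C6.

Step 13
Reactants: 16 (1S,4S,5S,7R,10R,11R)-7-(triisopropylsilyloxy)-3-demethyllongipin-8-en-1-ol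
Product: 17 (4S,5S,7R,10R,11R)-7-(triisopropylsilyloxy)-3-demethyllongipin-8-en-1-one
Conditions: Dess–Martin periodinane, NaHCO3, CH2Cl2, rt
Reagents that add atoms: none
Why: Dess–Martin oxidation converts the secondary alcohol into the C1 ketone under buffered conditions that leave the silyl ether and the alkene alone, and it removes the C1 stereocentre that only served as a carrier.

Step 14
Reactants: 17 (4S,5S,7R,10R,11R)-7-(triisopropylsilyloxy)-3-demethyllongipin-8-en-1-one
Product: 19 (4S,5S,7R,10R,11R)-7-(triisopropylsilyloxy)-3-demethyllongipina-2,8-dien-1-one, via trimethylsilyl enol ether 18 (not isolated)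
Conditions: LiN(iPr)2, Me3SiCl, THF, −78 °C; then Pd(OAc)2, MeCN, rt
Reagents that add atoms: chlorotrimethylsilane C[Si](C)(C)Cl (silyl group of intermediate 18 only)
Why: in this Saegusa–Ito oxidation the enolate can form only toward C2 because C11 is a bridgehead of the bicyclo[3.1.1]heptane, so silylation and Pd(OAc)2-mediated dehydrosilylation should give the C2=C3 enone.

Step 15
Reactants: 19 (4S,5S,7R,10R,11R)-7-(triisopropylsilyloxy)-3-demethyllongipina-2,8-dien-1-one
Product: 20 (3R,4S,5S,7R,10R,11R)-7-(triisopropylsilyloxy)longipin-8-en-1-one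
Conditions: Me2CuLi (from CuI and MeLi), Et2O, −40 °C
Reagents that add atoms: lithium dimethylcuprate [Li+].C[Cu-]C
Why: conjugate addition of the Gilman cuprate should place the methyl group on C3 from the face anti to the C10 methyl bridge, the less hindered face as in additions to pinene-type enones, which sets C3 as (R).

Step 16
Reactants: 20 (3R,4S,5S,7R,10R,11R)-7-(triisopropylsilyloxy)longipin-8-en-1-one
Product: 21 (3R,4S,5S,7S,8S,9S,10R,11R)-8,9-dihydroxy-7-(triisopropylsilyloxy)longipinan-1-one
Conditions: OsO4 (cat.), N-methylmorpholine N-oxide, acetone/H2O, rt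
Reagents that add atoms: N-methylmorpholine N-oxide C[N+]1([O-])CCOCC1; water O; osmium tetroxide O=[Os](=O)(=O)=O (catalytic oxygen carrier)
Why: Upjohn dihydroxylation adds two hydroxyls syn across C8=C9 and should do so from the face anti to the allylic C7 silyloxy group, the usual sense for osmylation of allylic ethers, which sets C8 and C9 cis to each other and trans to the C7 oxygen.

Step 17
Reactants: 21 (3R,4S,5S,7S,8S,9S,10R,11R)-8,9-dihydroxy-7-(triisopropylsilyloxy)longipinan-1-one
Product: 22 (3R,4S,5S,7S,8R,9S,10R,11R)-7,8,9-trihydroxylongipinan-1-one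
Conditions: Bu4NF, THF, rt
Reagents that add atoms: none
Why: fluoride-induced desilylation removes the remaining silyl ether and should give the free triol without affecting any stereocentre.

Step 18
Reactants: 22 (3R,4S,5S,7S,8R,9S,10R,11R)-7,8,9-trihydroxylongipinan-1-one; 23 angelic acid [(Z)-2-methylbut-2-enoic acid]
Product: 25 (3R,4S,5S,7S,8R,9S,10R,11R)-1-oxolongipinane-7,8,9-triyl tris[(Z)-2-methylbut-2-enoate] (CNP0138097.1), via angelic 2,4,6-trichlorobenzoic anhydride 24 (not isolated)
Conditions: 2,4,6-trichlorobenzoyl chloride, Et3N, toluene, rt; then 22, 80 °C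
Reagents that add atoms: 2,4,6-trichlorobenzoyl chloride O=C(Cl)c1c(Cl)cc(Cl)cc1Cl (acyl group of intermediate 24 only)
Why: Yamaguchi esterification through mixed anhydride 24 should acylate the three secondary alcohols, and leaving out a nucleophilic amine catalyst avoids addition–elimination at the β-carbon, so the (Z) geometry of the angelate units is kept.

**Compound list**

1 | isobutyryl chloride | CC(C)C(=O)Cl | starting material
2 | bis(trimethylsilyl)acetylene | C[Si](C)(C)C#C[Si](C)(C)C | starting material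
3 | 4-methyl-1-(trimethylsilyl)pent-1-yn-3-one | CC(C)C(=O)C#C[Si](C)(C)C | intermediate
4 | 4-methyl-1-(trimethylsilyl)-3-(trimethylsilyloxy)pent-3-en-1-yne | CC(C)=C(O[Si](C)(C)C)C#C[Si](C)(C)C | intermediate
5 | racemic ethyl 2-methyl-4-oxocyclohex-2-ene-1-carboxylate (Hagemann's ester) | CCOC(=O)C1CCC(=O)C=C1C | starting material
6 | ethyl (1R,4S)-4-hydroxy-2-methylcyclohex-2-ene-1-carboxylate (cis) | CCOC(=O)[C@H]1C(C)=C[C@@H](O)CC1 | intermediate
7 | ethyl (1R,4S)-4-(tert-butyldimethylsilyloxy)-2-methylcyclohex-2-ene-1-carboxylate | CCOC(=O)[C@H]1C(C)=C[C@@H](O[Si](C)(C)C(C)(C)C)CC1 | intermediate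
8 | (1R,4S)-4-(tert-butyldimethylsilyloxy)-2-methylcyclohex-2-ene-1-carbaldehyde | O=C[C@H]1C(C)=C[C@@H](O[Si](C)(C)C(C)(C)C)CC1 | intermediate
9 | (5S)-5-[(1R,4S)-4-(tert-butyldimethylsilyloxy)-2-methylcyclohex-2-en-1-yl]-5-hydroxy-4,4-dimethyl-1-(trimethylsilyl)pent-1-yn-3-one | C[Si](C)(C)C#CC(=O)C(C)(C)[C@@H](O)[C@H]1C(C)=C[C@@H](O[Si](C)(C)C(C)(C)C)CC1 | intermediate
10 | (1S)-1-[(1R,4S)-4-(tert-butyldimethylsilyloxy)-2-methylcyclohex-2-en-1-yl]-2,2-dimethyl-3-oxo-5-(trimethylsilyl)pent-4-yn-1-yl methanesulfonate | C[Si](C)(C)C#CC(=O)C(C)(C)[C@@H](OS(C)(=O)=O)[C@H]1C(C)=C[C@@H](O[Si](C)(C)C(C)(C)C)CC1 | intermediate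
11 | (1S,3S)-1-[(1R,4S)-4-(tert-butyldimethylsilyloxy)-2-methylcyclohex-2-en-1-yl]-3-hydroxy-2,2-dimethyl-5-(trimethylsilyl)pent-4-yn-1-yl methanesulfonate | C[Si](C)(C)C#C[C@@H](O)C(C)(C)[C@@H](OS(C)(=O)=O)[C@H]1C(C)=C[C@@H](O[Si](C)(C)C(C)(C)C)CC1 | intermediate
12 | (1S,3S)-1-[(1R,4S)-4-(tert-butyldimethylsilyloxy)-2-methylcyclohex-2-en-1-yl]-2,2-dimethyl-3-(triisopropylsilyloxy)-5-(trimethylsilyl)pent-4-yn-1-yl methanesulfonate | C[Si](C)(C)C#C[C@@H](O[Si](C(C)C)(C(C)C)C(C)C)C(C)(C)[C@@H](OS(C)(=O)=O)[C@H]1C(C)=C[C@@H](O[Si](C)(C)C(C)(C)C)CC1 | intermediate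
13 | (1S,3R,4Z)-1-[(1R,4S)-4-(tert-butyldimethylsilyloxy)-2-methylcyclohex-2-en-1-yl]-2,2-dimethyl-3-(triisopropylsilyloxy)-5-(trimethylsilyl)pent-4-en-1-yl methanesulfonate | C[Si](C)(C)/C=C\[C@@H](O[Si](C(C)C)(C(C)C)C(C)C)C(C)(C)[C@@H](OS(C)(=O)=O)[C@H]1C(C)=C[C@@H](O[Si](C)(C)C(C)(C)C)CC1 | intermediate
14 | tertiary cyclobutyl cation (charge at C10; C5–C11 bond formed; C1 silyl ether, C7 silyl ether and (Z)-vinylsilane chain on C5 intact) | C[Si](C)(C)/C=C\[C@@H](O[Si](C(C)C)(C(C)C)C(C)C)C(C)(C)[C@H]1[C@@H]2CC[C@H](O[Si](C)(C)C(C)(C)C)[C@H]1[C+]2C | intermediate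
15 | (1S,4S,5S,7R,10R,11R)-1-(tert-butyldimethylsilyloxy)-7-(triisopropylsilyloxy)-3-demethyllongipin-8-ene (3-demethyl = lacking the C3 methyl) | C1[C@@H](O[Si](C(C)C)(C(C)C)C(C)C)C(C)(C)[C@H]2[C@@H]3CC[C@H](O[Si](C)(C)C(C)(C)C)[C@H]2[C@]3(C)C=1 | intermediate
16 | (1S,4S,5S,7R,10R,11R)-7-(triisopropylsilyloxy)-3-demethyllongipin-8-en-1-ol | C1[C@@H](O[Si](C(C)C)(C(C)C)C(C)C)C(C)(C)[C@H]2[C@@H]3CC[C@H](O)[C@H]2[C@]3(C)C=1 | intermediate
17 | (4S,5S,7R,10R,11R)-7-(triisopropylsilyloxy)-3-demethyllongipin-8-en-1-one | C1[C@@H](O[Si](C(C)C)(C(C)C)C(C)C)C(C)(C)[C@H]2[C@@H]3CCC(=O)[C@H]2[C@]3(C)C=1 | intermediate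
18 | (4S,5S,7R,10R,11R)-7-(triisopropylsilyloxy)-1-(trimethylsilyloxy)-3-demethyllongipina-1,8-diene | C1[C@@H](O[Si](C(C)C)(C(C)C)C(C)C)C(C)(C)[C@H]2[C@@H]3CC=C(O[Si](C)(C)C)[C@H]2[C@]3(C)C=1 | intermediate
19 | (4S,5S,7R,10R,11R)-7-(triisopropylsilyloxy)-3-demethyllongipina-2,8-dien-1-one | C1[C@@H](O[Si](C(C)C)(C(C)C)C(C)C)C(C)(C)[C@H]2[C@@H]3C=CC(=O)[C@H]2[C@]3(C)C=1 | intermediate
20 | (3R,4S,5S,7R,10R,11R)-7-(triisopropylsilyloxy)longipin-8-en-1-one | C1[C@@H](O[Si](C(C)C)(C(C)C)C(C)C)C(C)(C)[C@H]2[C@@H]3[C@H](C)CC(=O)[C@H]2[C@]3(C)C=1 | intermediate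
21 | (3R,4S,5S,7S,8S,9S,10R,11R)-8,9-dihydroxy-7-(triisopropylsilyloxy)longipinan-1-one | O[C@@H]1[C@@H](O[Si](C(C)C)(C(C)C)C(C)C)C(C)(C)[C@H]2[C@@H]3[C@H](C)CC(=O)[C@H]2[C@]3(C)[C@@H]1O | intermediate
22 | (3R,4S,5S,7S,8R,9S,10R,11R)-7,8,9-trihydroxylongipinan-1-one | O[C@@H]1[C@@H](O)C(C)(C)[C@H]2[C@@H]3[C@H](C)CC(=O)[C@H]2[C@]3(C)[C@@H]1O | intermediate
23 | angelic acid [(Z)-2-methylbut-2-enoic acid] | C/C=C(/C)C(=O)O | starting material
24 | angelic 2,4,6-trichlorobenzoic anhydride | C/C=C(/C)C(=O)OC(=O)c1c(Cl)cc(Cl)cc1Cl | intermediate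
25 | (3R,4S,5S,7S,8R,9S,10R,11R)-1-oxolongipinane-7,8,9-triyl tris[(Z)-2-methylbut-2-enoate] (CNP0138097.1) | C/C=C(/C)C(=O)O[C@@H]1[C@@H](OC(=O)/C(C)=C\C)C(C)(C)[C@H]2[C@@H]3[C@H](C)CC(=O)[C@H]2[C@]3(C)[C@@H]1OC(=O)/C(C)=C\C | target

**Totals**

Total step count: 18. Longest linear sequence: 16 steps (5 to 25, steps 3–18).

**Steps most likely to fail**

1. Step 11 (proposed new method). What may go wrong: ionisation may proceed with hydride shift from C4 or methyl shift from C6 and end in elimination instead of π-participation; cation 14 may be captured by solvent or counter-ion, or collapse to its cyclopropylcarbinyl isomer; the tethered vinylsilane may fail to reach C10 on the face of the C5 bridge. Fallback, in two separately known reaction types, sets out from 13 and comes back at 15. Mesylate 13 is solvolysed in buffered aqueous CF3CH2OH (2,6-lutidine, 60 °C), the homoallyl-to-cyclobutyl solvolysis known for 3-methylbut-3-enyl sulfonates, so that water captures the cation and the tertiary cyclobutanol F1 is isolated. F1 is then ionised on its own with BF3·OEt2 in CH2Cl2 at −78 °C, and the tertiary cation is closed by the vinylsilane in a vinylsilane-terminated cation cyclisation to give 15.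

2. Step 6. What may go wrong: sluggish addition of the hindered tetrasubstituted enol silane 4, with competing enolisation and epimerisation at the α-stereocentre of 8 and erosion of Felkin–Anh selectivity. Fallback sets out from 8 and comes back at 9. Aldehyde 8 undergoes a Mukaiyama aldol (BF3·OEt2, CH2Cl2, −78 °C) with the more nucleophilic, commercial silyl ketene acetal of methyl isobutyrate to give the β-hydroxy ester F2. F2 is converted with MeNH(OMe)·HCl and iPrMgCl into the Weinreb amide F3, and addition of lithium (trimethylsilyl)acetylide to F3 gives ynone 9.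

3. Step 18. What may go wrong: isomerisation of the angelate double bond to the (E) tiglate geometry under forcing acylation, and incomplete acylation of the hydroxyls at C7 and C9, which are flanked by quaternary carbons. Fallback sets out from 22 and comes back at 25. Triol 22 is acylated three times with 2-[bis(2,2,2-trifluoroethoxy)phosphoryl]propanoic acid (dicyclohexylcarbodiimide, 4-dimethylaminopyridine), a small acid with no double bond to isomerise, to give the tris-phosphonate F4. A threefold Still–Gennari olefination of F4 with acetaldehyde (KN(SiMe3)2, 18-crown-6, THF, −78 °C) then builds the three (Z)-2-methylbut-2-enoate units and gives 25.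

**Further compounds**

F1 | step 11 | tertiary cyclobutanol: the C10 hydroxy compound with the C5–C11 bond formed (hydroxyl anti to C5; C1 silyl ether, C7 silyl ether and (Z)-vinylsilane chain intact) | C[Si](C)(C)/C=C\[C@@H](O[Si](C(C)C)(C(C)C)C(C)C)C(C)(C)[C@H]1[C@@H]2CC[C@H](O[Si](C)(C)C(C)(C)C)[C@H]1[C@]2(O)C
F2 | step 6 | methyl (3S)-3-[(1R,4S)-4-(tert-butyldimethylsilyloxy)-2-methylcyclohex-2-en-1-yl]-3-hydroxy-2,2-dimethylpropanoate | COC(=O)C(C)(C)[C@@H](O)[C@H]1C(C)=C[C@@H](O[Si](C)(C)C(C)(C)C)CC1
F3 | step 6 | (3S)-3-[(1R,4S)-4-(tert-butyldimethylsilyloxy)-2-methylcyclohex-2-en-1-yl]-3-hydroxy-N-methoxy-N,2,2-trimethylpropanamide | CON(C)C(=O)C(C)(C)[C@@H](O)[C@H]1C(C)=C[C@@H](O[Si](C)(C)C(C)(C)C)CC1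
F4 | step 18 | 7,8,9-tris-O-{2-[bis(2,2,2-trifluoroethoxy)phosphoryl]propanoyl} derivative of triol 22 | CC(C(=O)O[C@@H]1[C@@H](OC(=O)C(C)P(=O)(OCC(F)(F)F)OCC(F)(F)F)C(C)(C)[C@H]2[C@@H]3[C@H](C)CC(=O)[C@H]2[C@]3(C)[C@@H]1OC(=O)C(C)P(=O)(OCC(F)(F)F)OCC(F)(F)F)P(=O)(OCC(F)(F)F)OCC(F)(F)F
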